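Abbreviations used throughout: Ar = 4-(benzyloxy)-3,5-dimethoxyphenyl; TBS = tert-butyldimethylsilyl; Bpin = 4,4,5,5-tetramethyl-1,3,2-dioxaborolan-2-yl; (R)-TRIP = (R)-3,3'-bis(2,4,6-triisopropylphenyl)-1,1'-binaphthyl-2,2'-diyl hydrogen phosphate. Oxolanes are numbered O1, C2 (aryl), C3, C4, C5 (aryl), with C2 the aryl carbon that is cis to its neighbour C3. The dioxepin is numbered O1, C2, O3, C4, C5, C6=C7.

## The problem

Compound 18 is a 2,5-diaryl-3,4-bis(hydroxymethyl)oxolane with one five-membered ring, two identical syringyl groups on the carbons flanking the ring oxygen, and four contiguous stereocentres; in the numbering above it is 2S,3S,4S,5R, that is 2,3-cis, 3,4-trans, 4,5-trans and 2,5-cis. The two halves are constitutionally identical but stereochemically different, so the molecule has no symmetry element, and any dimerisation or two-directional approach has to break the symmetry at one benzylic carbon. C2 carries its aryl group cis to the C3 substituent, the less stable arrangement (the C2 epimer is all-trans), so C2 has to be set under kinetic control and must not equilibrate afterwards. The fragile parts are the two benzylic C–O bonds para to electron-rich phenols, which acid opens or epimerises through benzylic cations or quinone methides and which hydrogenolysis can cleave, and the oxidisable phenols themselves, which stay masked until the end. The enabling feature is the array O1–C2–C3–CH2OH: C2 is a benzylic carbon at the acetal level, and the carbon on C3 can be raised to the formyl level. C2–C3 then becomes an aldol-type bond between an oxocarbenium ion and an enol, and tying the enol oxygen back to C2 gives a 2-aryl-4,5-dihydro-1,3-dioxepin. The trans pair C4/C5 can be set by catalyst control in an acyclic precursor and can then direct both new centres: C3 through allylic strain in the enol ether, C2 through the preferred envelope of the closing ring.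

## Retrosynthesis

**18 ⇒ 17 ⇒ 16.** The last bonds cut are the two aryl O–benzyl bonds (17 to 18, hydrogenolysis) and the O–Si bond (16 to 17, fluoride). Benzyl ethers are preferred to silyl or acyl groups on the phenols because they pass through alkoxide base, the Ru carbene and the silyl triflate unchanged, and they damp ionisation of the benzylic C–O bonds. The silyl ether on the C4 hydroxymethyl group is the one that boronate 4 brings along. The skeleton is not simplified here; the forward steps only have to stop at the aryl ethers and spare the two ring C–O bonds.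

**16 ⇒ 15.** Raising the C3 hydroxymethyl group to the aldehyde 15 changes no skeletal bond but exposes the β-alkoxy aldehyde O1–C2–C3–CHO, the retron of an aldol-type addition to an oxocarbenium ion. The price is an epimerisable C3, so the forward reduction must follow the C–C bond formation at once.

**15 ⇒ 13.** Cutting C2–C3 of 15 and joining the formyl oxygen to C2 gives the seven-membered enol acetal 13 (through ion pair 14 in the forward sense). The neighbouring cuts are C3–C4 (a dimerisation), the two aryl–carbon bonds, and C4–C5 with O1–C5 (the three roads below). Against them, this cut makes one C–C bond and two stereocentres in a single intramolecular step steered by the two centres already present, and both aryl-bearing carbons come from the same aldehyde 3. Precursor 13 has only two stereocentres that matter, C4 and C5, because the acetal carbon is lost on ionisation. The forward reaction must close cis at C2/C3 under kinetic control.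

**13 ⇒ 12.** The C6=C7 double bond of 13 is cut by a metathesis transform to the acyclic diene 12. The usual entry to this ring system, double-bond migration in a preformed cyclic allylic acetal, would have to create C5 during the migration; the metathesis keeps C5 as set in 8. The forward step must form a seven-membered cyclic enol ether from a vinyl acetal without acid.

**12 ⇒ 11 ⇒ 8 + 9.** The vinyl group of 12 is traced to the 2-bromoethyl group of 11 (elimination), and the acetal C–O bond of 11 is cut to the secondary alcohol 8 and the symmetric acetal 9. A mixed acyclic acetal cannot be made cleanly by equilibrating two alcohols with an aldehyde, so the forward step must replace exactly one alkoxy group of 9 by 8 under non-equilibrating conditions (via salt 10). Both 8 and 9 are one step from aldehyde 3.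

**8 ⇒ 3 + 6; 9 ⇒ 3.** In 8 the bond between the carbinol and allylic carbons is cut to aldehyde 3 and the (E)-allylboronate 6; 9 is the acetal of the same aldehyde. An allylboration is preferred to an aldol sequence because it sets both centres and delivers the vinyl and protected hydroxymethyl groups at the right oxidation level in one step. The forward reaction must be anti-selective (from the E geometry of 6) and enantioselective (from a chiral catalyst), passing through borate 7.

**6 ⇒ 4; 3 ⇒ 1 + 2.** Boronate 6 is the one-carbon homologue of the catalogue alkenylboronate 4 (through ate complex 5). Aldehyde 3 is the benzyl ether of syringaldehyde 1, made with benzyl bromide 2.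

## Roads not taken

**Alternative 1:** The cut is C3–C4 together with both benzylic C–O bonds, and the starting material is sinapic acid A1. Aerobic laccase oxidation would couple two phenoxy radicals derived from A1 at their β-carbons, and each carboxyl group would trap the opposite quinone methide to give the bis-lactone A2. This is the shortest conceivable entry: one step from A1, a commodity acid, builds the whole carbon skeleton without protecting groups, and in step count it beats the chosen plan clearly. Its weak points are structural. The radical coupling is achiral, so A2 is racemic and the single enantiomer would need a resolution. After hydride reduction of both lactones, the oxolane would have to be closed between the two benzylic positions with inversion at exactly one of them to reach the 2,5-cis pattern. That closure must happen in the presence of two primary hydroxyls competing for the same benzylic carbons and of free para-phenols that favour ionisation and thermodynamic (all-trans or furofuran-type) outcomes. Against the brevity of this road the chosen plan sets catalyst-controlled absolute configuration and a ring closure whose stereochemical course is programmed by the substrate.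

**Alternative 2:** The cut is at both aryl–carbonyl bonds of a 1,4-diketone. The C2-symmetric bis-Weinreb amide A3 would take up two equivalents of the aryllithium A4 to give diketone A5. The merits are real: the 3,4-trans pair is secure from the start, both aryl groups arrive in one operation, and mono-activation of either homotopic carbinol after reduction would give the unsymmetrical 2,5-cis pattern by a stereospecific invertive closure. That closure is arguably more predictable at C2 than a kinetic cyclisation. The weak points are these: A3 is itself several steps from the chiral pool; A5 is a β-alkoxy ketone with enolisable α-centres, open to epimerisation and loss of benzyloxide under the basic addition; and both ketones must then be reduced with the same facial sense, two further stereocentres set by reagent or 1,3-induction. The chosen plan avoids enolisable ketones next to stereocentres and makes C2 and C3 together with the C–C bond, but it has to accept that its C2 selectivity is kinetic and not stereospecific.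

**Alternative 3:** The cut is C4–C5 and O1–C5. The alkylidene β-keto ester A6 would be attacked at its β-carbon by the chiral sulfonium ylide A7, and the enolate oxygen would displace the sulfide to close the trans-4,5-dihydrofuran A8. This is convergent, sets the 4,5-trans pair and the absolute configuration in the ring-forming step, and reaches a five-membered ring earlier than the chosen plan. The difficulty is what remains: C2 and C3 of A8 are a tetrasubstituted, ester-conjugated enol ether. A syn hydrogenation would give 2,3-cis, but it would have to approach from the face carrying the adjacent silyloxymethyl group to give 3,4-trans and 2,5-cis, against the usual steric bias. Forcing conditions would also threaten the benzyl ethers and the benzylic C5–O bond, and ionic reductions favour the trans arrangement at C2/C3. The chosen plan sets C2 and C3 during ring formation under control of C4 and C5, and pays for this with a longer sequence to its cyclisation substrate.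

Key step: step 8

## Route

Assumption: the facial sense of (R)-TRIP with aldehyde 3 and the γ-substituted boronate 6 is taken to be the one established for aryl aldehydes with (E)-crotyl pinacol boronate (Re-face attack, here giving the 1R,2S alcohol); if it is the opposite, (S)-TRIP is used.

Step 1
Reactants: 1 syringaldehyde; 2 benzyl bromide
Product: 3 4-(benzyloxy)-3,5-dimethoxybenzaldehyde
Conditions: K2CO3, DMF, 60 °C
Reagents that add atoms: none
Why: Williamson ether synthesis on the only nucleophilic site; the benzyl ether is inert to every later reagent up to the final hydrogenolysis.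

Step 2
Reactants: 4 tert-butyldimethyl{[(2E)-3-(Bpin)prop-2-en-1-yl]oxy}silane
Product: 6 tert-butyldimethyl{[(2E)-4-(Bpin)but-2-en-1-yl]oxy}silane, via lithium chloromethyl borate complex 5 (not isolated)
Conditions: ICH2Cl, n-BuLi, THF, −78 °C to rt
Reagents that add atoms: chloroiodomethane, ClCI
Why: Matteson homologation; chloromethyllithium formed in the presence of 4 adds to boron, and 1,2-migration of the alkenyl group with loss of chloride inserts one CH2 with retention of the E geometry.

Step 3
Reactants: 3 4-(benzyloxy)-3,5-dimethoxybenzaldehyde; 6 tert-butyldimethyl{[(2E)-4-(Bpin)but-2-en-1-yl]oxy}silane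
Product: 8 (1R,2S)-1-Ar-2-[(TBS-oxy)methyl]but-3-en-1-ol, via O-pinacolboryl ether 7 (not isolated)
Conditions: 6 (1.2 equiv), (R)-TRIP (5 mol%), 4 Å MS, toluene, −30 °C; aq. NaHCO3 work-up
Reagents that add atoms: none
Why: Chiral phosphoric acid-catalysed allylboration through a closed Zimmerman–Traxler chair; the E boronate places the silyloxymethyl group equatorial and gives the anti relationship, and the catalyst, hydrogen-bonded to a boronate oxygen and the formyl hydrogen, selects the Re face of the aldehyde (1R), which fixes 2S.

Step 4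
Reactants: 3 4-(benzyloxy)-3,5-dimethoxybenzaldehyde
Product: 9 2-(benzyloxy)-5-[bis(2-bromoethoxy)methyl]-1,3-dimethoxybenzene
Conditions: Me3SiOCH2CH2Br (2.2 equiv), Me3SiOTf (5 mol%), CH2Cl2, −78 °C; pyridine quench
Reagents that add atoms: (2-bromoethoxy)trimethylsilane, C[Si](C)(C)OCCBr
Why: Silyl triflate-catalysed acetalisation of an aldehyde with an alkoxysilane, driven by formation of the disiloxane at low temperature; it avoids hot protic acid on an electron-rich aldehyde and on the bromo alcohol.

Step 5
Reactants: 9 2-(benzyloxy)-5-[bis(2-bromoethoxy)methyl]-1,3-dimethoxybenzene; 8 (1R,2S)-1-Ar-2-[(TBS-oxy)methyl]but-3-en-1-ol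
Product: 11 2-(benzyloxy)-5-[(2-bromoethoxy){[(1R,2S)-1-Ar-2-[(TBS-oxy)methyl]but-3-en-1-yl]oxy}methyl]-1,3-dimethoxybenzene (both epimers at the acetal carbon), via collidinium salt 10 (not isolated)
Conditions: 9 (2.0 equiv), Et3SiOTf (1.8 equiv), 2,4,6-collidine (3 equiv), CH2Cl2, 0 °C; then 8 (1.0 equiv), 0 °C to rt
Reagents that add atoms: none
Why: Mixed acetal formation through a pyridinium salt: the silyl triflate and the hindered pyridine replace one alkoxy group of 9 by collidine, and alcohol 8 then displaces the collidine under buffered, non-equilibrating conditions, so the acetal does not scramble; 9 is kept in excess over the silyl triflate so that 8 is not silylated, and the epimeric acetal carbon is of no consequence because it is ionised in step 8.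

Step 6
Reactants: 11 2-(benzyloxy)-5-[(2-bromoethoxy){[(1R,2S)-1-Ar-2-[(TBS-oxy)methyl]but-3-en-1-yl]oxy}methyl]-1,3-dimethoxybenzene
Product: 12 2-(benzyloxy)-5-[(ethenyloxy){[(1R,2S)-1-Ar-2-[(TBS-oxy)methyl]but-3-en-1-yl]oxy}methyl]-1,3-dimethoxybenzene (both epimers at the acetal carbon)
Conditions: KOt-Bu, THF, 0 °C to rt
Reagents that add atoms: none
Why: E2 dehydrobromination of a 2-bromoethyl ether to the vinyl ether; the only β-hydrogens are those next to oxygen, and the acetal, silyl ether and benzyl ethers are stable to alkoxide.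

Step 7
Reactants: 12 2-(benzyloxy)-5-[(ethenyloxy){[(1R,2S)-1-Ar-2-[(TBS-oxy)methyl]but-3-en-1-yl]oxy}methyl]-1,3-dimethoxybenzene
Product: 13 (4R,5S)-2,4-di-Ar-5-[(TBS-oxy)methyl]-4,5-dihydro-1,3-dioxepine (2R and 2S epimers; 2R is the 2,4-cis isomer)
Conditions: RuCl2(=CHPh)(H2IMes)(PCy3) (second-generation Grubbs catalyst, 5–10 mol%), degassed toluene (5 mM), 70 °C; chromatography on Et3N-deactivated silica
Reagents that add atoms: none
Why: Ring-closing metathesis between a monosubstituted alkene and a vinyl ether; the carbene loads on the alkene and closes onto the enol ether with loss of the two terminal methylene groups, giving the seven-membered cyclic enol acetal with C4 and C5 untouched.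

Step 8
Reactants: 13 (4R,5S)-2,4-di-Ar-5-[(TBS-oxy)methyl]-4,5-dihydro-1,3-dioxepine
Product: 15 (2S,3R,4S,5R)-2,5-di-Ar-4-[(TBS-oxy)methyl]oxolane-3-carbaldehyde, via ring-opened oxocarbenium silyl enol ether triflate 14 (not isolated)
Conditions: Me3SiOTf (20 mol%), CH2Cl2, −78 °C; Et3N then aq. NaHCO3 at −78 °C; crude product taken on at once
Reagents that add atoms: none
Why: Me3SiOTf silylates the enol-ether oxygen O1 of 13 and the C2–O1 bond ionises to the aryl-stabilised (E)-oxocarbenium ion tethered to a (Z)-silyl enol ether (14); the enol carbon C6 adds to C2 and the silyl group leaves the new formyl oxygen, so the acid is turned over. The closest known reaction is the Lewis acid-mediated [1,3] O-to-C ring contraction of 2-aryl-4,5-dihydro-1,3-dioxepins to 2-aryl-oxolane-3-carbaldehydes, an intramolecular Mukaiyama-type aldol addition related to the Petasis–Ferrier rearrangement, which is cis-selective at low temperature; here it is applied to a 4,5-disubstituted member of that class. The one ring formed (O3, C2, C6, C5, C4 of 13) closes in a 5-endo-trig mode at the C2=O3 cation, with the enol double bond exocyclic. The new C3 is controlled by C5 of 13: allylic 1,3-strain in the (Z)-enol ether holds the C5–H in the plane of the double bond, the cation attacks the face on which C4 lies, and the formyl group finishes trans to the silyloxymethyl group. The new C2 is controlled by C4 of 13: the (E)-oxocarbenium ion closes with the C4–H near its plane and the C4 aryl group pseudo-equatorial, which puts the two aryl groups cis across the ring oxygen. Because the substrate is 4,5-trans, both preferences are met in one envelope, which is also the 2,3-cis mode that the parent reaction follows kinetically; the 2,3-trans mode would force the silyloxymethyl group into the strained inside position. Both C2 epimers of 13 give the same ion 14, so the acetal mixture converges. The step needs kinetic control because the C2 epimer of 15 is all-trans and more stable; low temperature, substoichiometric acid and a cold amine quench guard against re-ionisation, and the benzyl ethers temper ionisation of the benzylic C4–O3 bond.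

Step 9
Reactants: 15 (2S,3R,4S,5R)-2,5-di-Ar-4-[(TBS-oxy)methyl]oxolane-3-carbaldehyde
Product: 16 {(2S,3S,4S,5R)-2,5-di-Ar-4-[(TBS-oxy)methyl]oxolan-3-yl}methanol
Conditions: NaBH4, MeOH/THF, −20 to 0 °C, on the crude aldehyde
Reagents that add atoms: none
Why: Borohydride reduction of the aldehyde, fast at low temperature and carried out before the α-centre can epimerise; it removes the only acidic C–H and fixes C3 (the descriptor changes from R to S only because the substituent priorities change).

Step 10
Reactants: 16 {(2S,3S,4S,5R)-2,5-di-Ar-4-[(TBS-oxy)methyl]oxolan-3-yl}methanol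
Product: 17 [(2S,3S,4S,5R)-2,5-di-Ar-oxolane-3,4-diyl]dimethanol
Conditions: Bu4NF, THF, 0 °C to rt
Reagents that add atoms: none
Why: Fluoride-mediated desilylation driven by the Si–F bond; benzyl ethers and the ring are inert to it.

Step 11
Reactants: 17 [(2S,3S,4S,5R)-2,5-di-Ar-oxolane-3,4-diyl]dimethanol
Product: 18 4,4'-[(2S,3S,4S,5R)-3,4-bis(hydroxymethyl)oxolane-2,5-diyl]bis(2,6-dimethoxyphenol)
Conditions: H2 (1 atm), 10% Pd/C, EtOAc/MeOH, rt, stopped after uptake of two equivalents
Reagents that add atoms: none
Why: Catalytic hydrogenolysis of the two aryl benzyl ethers, which cleave much faster than the cyclic dibenzylic ether under neutral conditions; no stereocentre is touched.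

## Compound list

1 | syringaldehyde (4-hydroxy-3,5-dimethoxybenzaldehyde) | COc1cc(C=O)cc(OC)c1O | starting material
2 | benzyl bromide | BrCc1ccccc1 | starting material
3 | 4-(benzyloxy)-3,5-dimethoxybenzaldehyde | O=Cc1cc(OC)c(OCc2ccccc2)c(OC)c1 | intermediate
4 | tert-butyldimethyl{[(2E)-3-(4,4,5,5-tetramethyl-1,3,2-dioxaborolan-2-yl)prop-2-en-1-yl]oxy}silane | CC(C)(C)[Si](C)(C)OC/C=C/B1OC(C)(C)C(C)(C)O1 | starting material
5 | lithium (chloromethyl){(1E)-3-[(tert-butyldimethylsilyl)oxy]prop-1-en-1-yl}(pinacolato)borate (not isolated) | [Li+].ClC[B-]1(/C=C/CO[Si](C)(C)C(C)(C)C)OC(C)(C)C(C)(C)O1 | intermediate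
6 | tert-butyldimethyl{[(2E)-4-(4,4,5,5-tetramethyl-1,3,2-dioxaborolan-2-yl)but-2-en-1-yl]oxy}silane | CC(C)(C)[Si](C)(C)OC/C=C/CB1OC(C)(C)C(C)(C)O1 | intermediate
7 | 2-{[(1R,2S)-1-Ar-2-[(TBS-oxy)methyl]but-3-en-1-yl]oxy}-4,4,5,5-tetramethyl-1,3,2-dioxaborolane (not isolated) | CC1(C)OB(O[C@@H](c2cc(OC)c(OCc3ccccc3)c(OC)c2)[C@H](CO[Si](C)(C)C(C)(C)C)C=C)OC1(C)C | intermediate
8 | (1R,2S)-1-[4-(benzyloxy)-3,5-dimethoxyphenyl]-2-{[(tert-butyldimethylsilyl)oxy]methyl}but-3-en-1-ol | O[C@@H](c1cc(OC)c(OCc2ccccc2)c(OC)c1)[C@H](CO[Si](C)(C)C(C)(C)C)C=C | intermediate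
9 | 2-(benzyloxy)-5-[bis(2-bromoethoxy)methyl]-1,3-dimethoxybenzene | BrCCOC(OCCBr)c1cc(OC)c(OCc2ccccc2)c(OC)c1 | intermediate
10 | 1-{[4-(benzyloxy)-3,5-dimethoxyphenyl](2-bromoethoxy)methyl}-2,4,6-trimethylpyridinium trifluoromethanesulfonate (not isolated) | Cc1cc(C)[n+](C(OCCBr)c2cc(OC)c(OCc3ccccc3)c(OC)c2)c(C)c1.[O-]S(=O)(=O)C(F)(F)F | intermediate
11 | 2-(benzyloxy)-5-[(2-bromoethoxy){[(1R,2S)-1-Ar-2-[(TBS-oxy)methyl]but-3-en-1-yl]oxy}methyl]-1,3-dimethoxybenzene, both epimers at the acetal carbon | BrCCOC(O[C@@H](c1cc(OC)c(OCc2ccccc2)c(OC)c1)[C@H](CO[Si](C)(C)C(C)(C)C)C=C)c1cc(OC)c(OCc2ccccc2)c(OC)c1 | intermediate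
12 | 2-(benzyloxy)-5-[(ethenyloxy){[(1R,2S)-1-Ar-2-[(TBS-oxy)methyl]but-3-en-1-yl]oxy}methyl]-1,3-dimethoxybenzene, both epimers at the acetal carbon | C=COC(O[C@@H](c1cc(OC)c(OCc2ccccc2)c(OC)c1)[C@H](CO[Si](C)(C)C(C)(C)C)C=C)c1cc(OC)c(OCc2ccccc2)c(OC)c1 | intermediate
13 | (4R,5S)-2,4-bis[4-(benzyloxy)-3,5-dimethoxyphenyl]-5-{[(tert-butyldimethylsilyl)oxy]methyl}-4,5-dihydro-1,3-dioxepine, 2R (2,4-cis) and 2S epimers | C1(c2cc(OC)c(OCc3ccccc3)c(OC)c2)O[C@@H](c2cc(OC)c(OCc3ccccc3)c(OC)c2)[C@H](CO[Si](C)(C)C(C)(C)C)C=CO1 | intermediate
14 | O-[(1R,2S,3Z)-1-Ar-2-[(TBS-oxy)methyl]-4-(trimethylsilyloxy)but-3-en-1-yl] oxocarbenium ion of aldehyde 3, trifluoromethanesulfonate (not isolated) | C[Si](C)(C)O/C=C\[C@@H](CO[Si](C)(C)C(C)(C)C)[C@H](c1cc(OC)c(OCc2ccccc2)c(OC)c1)[O+]=Cc1cc(OC)c(OCc2ccccc2)c(OC)c1.[O-]S(=O)(=O)C(F)(F)F | intermediate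
15 | (2S,3R,4S,5R)-2,5-bis[4-(benzyloxy)-3,5-dimethoxyphenyl]-4-{[(tert-butyldimethylsilyl)oxy]methyl}oxolane-3-carbaldehyde | COc1cc([C@H]2O[C@@H](c3cc(OC)c(OCc4ccccc4)c(OC)c3)[C@H](CO[Si](C)(C)C(C)(C)C)[C@H]2C=O)cc(OC)c1OCc1ccccc1 | intermediate
16 | {(2S,3S,4S,5R)-2,5-bis[4-(benzyloxy)-3,5-dimethoxyphenyl]-4-{[(tert-butyldimethylsilyl)oxy]methyl}oxolan-3-yl}methanol | COc1cc([C@H]2O[C@@H](c3cc(OC)c(OCc4ccccc4)c(OC)c3)[C@H](CO[Si](C)(C)C(C)(C)C)[C@H]2CO)cc(OC)c1OCc1ccccc1 | intermediate
17 | {(2S,3S,4S,5R)-2,5-bis[4-(benzyloxy)-3,5-dimethoxyphenyl]oxolane-3,4-diyl}dimethanol | COc1cc([C@H]2O[C@@H](c3cc(OC)c(OCc4ccccc4)c(OC)c3)[C@H](CO)[C@H]2CO)cc(OC)c1OCc1ccccc1 | intermediate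
18 | 4,4'-[(2S,3S,4S,5R)-3,4-bis(hydroxymethyl)oxolane-2,5-diyl]bis(2,6-dimethoxyphenol) (2,3-cis, 3,4-trans, 4,5-trans) | COc1cc([C@H]2O[C@@H](c3cc(OC)c(O)c(OC)c3)[C@H](CO)[C@H]2CO)cc(OC)c1O | target

## Step count and least certain steps

Total: 11 steps. Longest linear sequence: 9 steps (1 → 3 → 8 → 11 → 12 → 13 → 15 → 16 → 17 → 18; the branch from 4 through 6 is equally long).

**Step 8 (key step).** The most likely failure is loss of kinetic control: re-ionisation at C2 or reversible C2–C3 cleavage drains the 2,3-cis aldehyde into the more stable all-trans C2 epimer. Competing ionisation of the benzylic C4–O3 bond next to the electron-rich aryl group would scramble the aryl-bearing centre, and the α-centre of the aldehyde can epimerise on work-up. The fallback sets out from 8 and returns at 15, forming the same C2–C3 bond irreversibly with a carbon nucleophile that cannot re-open. Cross-metathesis of 8 with allyltrimethylsilane over RuCl2(=CHPh)(H2IMes)(PCy3) would give (1R,2S,3E)-1-Ar-2-[(TBS-oxy)methyl]-5-(trimethylsilyl)pent-3-en-1-ol F1. Condensation of F1 with aldehyde 3 (Me3SiOTf, CH2Cl2, −78 °C) generates the same oxocarbenium ion, which is captured by the allylsilane in an intramolecular Sakurai reaction; the same envelope with both ring substituents pseudo-equatorial is expected, and loss of the silyl group makes the closure irreversible. This gives (2S,3R,4S,5R)-2,5-di-Ar-3-ethenyl-4-[(TBS-oxy)methyl]oxolane F2. Lemieux–Johnson cleavage of the vinyl group (OsO4 cat., NaIO4, 2,6-lutidine) then releases 15 with no Lewis acid present, and it is reduced at once as in step 9.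

**Step 5 (mixed acetal).** The hindered secondary benzylic alcohol may add too slowly to the collidinium salt, so that silyl transfer to the alcohol or alkoxy scrambling at the easily ionised aryl acetal takes over. The fallback sets out from 8 and returns at 11, building the acetal carbon by partial reduction of an ester. Esterification of 8 with commercial 4-(benzyloxy)-3,5-dimethoxybenzoic acid (DCC, DMAP) gives (1R,2S)-1-Ar-2-[(TBS-oxy)methyl]but-3-en-1-yl 4-(benzyloxy)-3,5-dimethoxybenzoate F3. Reductive acetylation (i-Bu2AlH, −78 °C; then Ac2O, pyridine, DMAP) gives the α-acetoxy ether acetoxy(Ar)methyl (1R,2S)-1-Ar-2-[(TBS-oxy)methyl]but-3-en-1-yl ether F4. Exchange of the acetate for 2-bromoethanol under BF3·OEt2 at −78 °C, a glycosylation-type substitution, then gives 11.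

**Step 7 (ring-closing metathesis).** The catalyst may be sequestered as an unreactive alkoxycarbene at the vinyl ether, initiation at the allylically branched alkene may be slow, Ru hydrides formed on heating may migrate the double bonds, and the enol acetal may decompose on traces of acid. The fallback sets out from 8 and returns at 15, generating the oxocarbenium ion and enol pair of step 8 without a dioxepin. Silylation (Et3SiCl, imidazole) gives triethyl{[(1R,2S)-1-Ar-2-[(TBS-oxy)methyl]but-3-en-1-yl]oxy}silane F5. Hydroboration–oxidation (9-BBN-H; NaOH, H2O2) gives (3S,4R)-4-Ar-3-[(TBS-oxy)methyl]-4-(triethylsilyloxy)butan-1-ol F6. Dess–Martin oxidation gives (3S,4R)-4-Ar-3-[(TBS-oxy)methyl]-4-(triethylsilyloxy)butanal F7. Enol silylation (i-Pr3SiOTf, Et3N) gives triethyl{[(1R,2S,3Z)-1-Ar-2-[(TBS-oxy)methyl]-4-(triisopropylsilyloxy)but-3-en-1-yl]oxy}silane F8. Treatment of F8 with aldehyde 3 and Me3SiOTf at −78 °C (silyl ether–aldehyde condensation to the oxocarbenium ion, then intramolecular Mukaiyama-type addition) would give 15.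

**Step 3 (allylboration).** Facial and anti selectivity may be eroded with the γ-silyloxymethyl boronate, the electron-rich aldehyde may react slowly, and a 1,3-boron shift in 6 could scramble the E geometry before addition. The fallback sets out from 3 and returns at 8. Iridium-catalysed transfer-hydrogenative anti-(hydroxymethyl)allylation of 3 uses the cyclic carbonate of (Z)-but-2-ene-1,4-diol as allyl donor ([Ir(cod)Cl]2, SEGPHOS enantiomer chosen for the 1R,2S product, a 3-nitrobenzoic acid co-catalyst, i-PrOH as reductant). It would give (1R,2S)-1-Ar-2-ethenylpropane-1,3-diol F9, whose primary hydroxyl is silylated selectively (TBSCl, imidazole) to give 8.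

## Further compounds

F1 | step 8 | (1R,2S,3E)-1-[4-(benzyloxy)-3,5-dimethoxyphenyl]-2-{[(tert-butyldimethylsilyl)oxy]methyl}-5-(trimethylsilyl)pent-3-en-1-ol | O[C@@H](c1cc(OC)c(OCc2ccccc2)c(OC)c1)[C@H](CO[Si](C)(C)C(C)(C)C)/C=C/C[Si](C)(C)C
F2 | step 8 | (2S,3R,4S,5R)-2,5-bis[4-(benzyloxy)-3,5-dimethoxyphenyl]-3-ethenyl-4-{[(tert-butyldimethylsilyl)oxy]methyl}oxolane | COc1cc([C@H]2O[C@@H](c3cc(OC)c(OCc4ccccc4)c(OC)c3)[C@H](CO[Si](C)(C)C(C)(C)C)[C@H]2C=C)cc(OC)c1OCc1ccccc1
F3 | step 5 | (1R,2S)-1-[4-(benzyloxy)-3,5-dimethoxyphenyl]-2-{[(tert-butyldimethylsilyl)oxy]methyl}but-3-en-1-yl 4-(benzyloxy)-3,5-dimethoxybenzoate | O=C(O[C@@H](c1cc(OC)c(OCc2ccccc2)c(OC)c1)[C@H](CO[Si](C)(C)C(C)(C)C)C=C)c1cc(OC)c(OCc2ccccc2)c(OC)c1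
F4 | step 5 | [4-(benzyloxy)-3,5-dimethoxyphenyl]{[(1R,2S)-1-[4-(benzyloxy)-3,5-dimethoxyphenyl]-2-{[(tert-butyldimethylsilyl)oxy]methyl}but-3-en-1-yl]oxy}methyl acetate, both epimers at the acetal carbon | CC(=O)OC(O[C@@H](c1cc(OC)c(OCc2ccccc2)c(OC)c1)[C@H](CO[Si](C)(C)C(C)(C)C)C=C)c1cc(OC)c(OCc2ccccc2)c(OC)c1
F5 | step 7 | triethyl{[(1R,2S)-1-[4-(benzyloxy)-3,5-dimethoxyphenyl]-2-{[(tert-butyldimethylsilyl)oxy]methyl}but-3-en-1-yl]oxy}silane | CC[Si](CC)(CC)O[C@@H](c1cc(OC)c(OCc2ccccc2)c(OC)c1)[C@H](CO[Si](C)(C)C(C)(C)C)C=C
F6 | step 7 | (3S,4R)-4-[4-(benzyloxy)-3,5-dimethoxyphenyl]-3-{[(tert-butyldimethylsilyl)oxy]methyl}-4-[(triethylsilyl)oxy]butan-1-ol | CC[Si](CC)(CC)O[C@@H](c1cc(OC)c(OCc2ccccc2)c(OC)c1)[C@H](CO[Si](C)(C)C(C)(C)C)CCO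
F7 | step 7 | (3S,4R)-4-[4-(benzyloxy)-3,5-dimethoxyphenyl]-3-{[(tert-butyldimethylsilyl)oxy]methyl}-4-[(triethylsilyl)oxy]butanal | CC[Si](CC)(CC)O[C@@H](c1cc(OC)c(OCc2ccccc2)c(OC)c1)[C@H](CO[Si](C)(C)C(C)(C)C)CC=O
F8 | step 7 | triethyl{[(1R,2S,3Z)-1-[4-(benzyloxy)-3,5-dimethoxyphenyl]-2-{[(tert-butyldimethylsilyl)oxy]methyl}-4-[(triisopropylsilyl)oxy]but-3-en-1-yl]oxy}silane | CC[Si](CC)(CC)O[C@@H](c1cc(OC)c(OCc2ccccc2)c(OC)c1)[C@H](CO[Si](C)(C)C(C)(C)C)/C=C\O[Si](C(C)C)(C(C)C)C(C)C
F9 | step 3 | (1R,2S)-1-[4-(benzyloxy)-3,5-dimethoxyphenyl]-2-ethenylpropane-1,3-diol | O[C@@H](c1cc(OC)c(OCc2ccccc2)c(OC)c1)[C@H](CO)C=C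
A1 | alternative 1 | sinapic acid, (2E)-3-(4-hydroxy-3,5-dimethoxyphenyl)prop-2-enoic acid | COc1cc(/C=C/C(=O)O)cc(OC)c1O
A2 | alternative 1 | 2,6-bis(4-hydroxy-3,5-dimethoxyphenyl)-3,7-dioxabicyclo[3.3.0]octane-4,8-dione, cis-fused with both aryl groups exo (one enantiomer of the racemate drawn) | O=C1O[C@@H](c3cc(OC)c(O)c(OC)c3)[C@H]2[C@@H]1[C@H](c4cc(OC)c(O)c(OC)c4)OC2=O
A3 | alternative 2 | (2S,3S)-2,3-bis[(benzyloxy)methyl]-N1,N4-dimethoxy-N1,N4-dimethylbutanediamide | CON(C)C(=O)[C@H](COCc1ccccc1)[C@@H](COCc1ccccc1)C(=O)N(C)OC
A4 | alternative 2 | [4-(benzyloxy)-3,5-dimethoxyphenyl]lithium | [Li]c1cc(OC)c(OCc2ccccc2)c(OC)c1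
A5 | alternative 2 | (2S,3S)-1,4-bis[4-(benzyloxy)-3,5-dimethoxyphenyl]-2,3-bis[(benzyloxy)methyl]butane-1,4-dione | COc1cc(cc(OC)c1OCc1ccccc1)C(=O)[C@H](COCc1ccccc1)[C@@H](COCc1ccccc1)C(=O)c1cc(OC)c(OCc2ccccc2)c(OC)c1
A6 | alternative 3 | methyl 2-[4-(benzyloxy)-3,5-dimethoxybenzoyl]-4-[(tert-butyldimethylsilyl)oxy]but-2-enoate (E/Z mixture) | COC(=O)C(=CCO[Si](C)(C)C(C)(C)C)C(=O)c1cc(OC)c(OCc2ccccc2)c(OC)c1
A7 | alternative 3 | (2R,5R)-2,5-dimethylthiolanium [4-(benzyloxy)-3,5-dimethoxyphenyl]methylide | C[C@@H]1CC[C@@H](C)[S+]1[CH-]c1cc(OC)c(OCc2ccccc2)c(OC)c1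
A8 | alternative 3 | methyl (4S,5R)-2,5-bis[4-(benzyloxy)-3,5-dimethoxyphenyl]-4-{[(tert-butyldimethylsilyl)oxy]methyl}-4,5-dihydrofuran-3-carboxylate (4,5-trans) | COC(=O)C1=C(c2cc(OC)c(OCc3ccccc3)c(OC)c2)O[C@@H](c2cc(OC)c(OCc3ccccc3)c(OC)c2)[C@@H]1CO[Si](C)(C)C(C)(C)C
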